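**Strategy.** Everything rests on a [3+3] disconnection of ring A (eudesmane numbering). The ketone unit C3–C4–C5, nucleophilic at both α-carbons, is united with the enoate unit C10–C1–C2, electrophilic at both ends. In one operation an acyclic keto (Z)-enoate undergoes an intramolecular Michael–Claisen cascade that closes ring B at C5–C10, creating the quaternary C10, and ring A at C2–C3, giving a trans-fused decalin-2,4-dione. The step exploits the oxygen-bearing C4, flanked by the enolisable C3 and C5, and the C9 oxygen, allylic to the acceptor, whose stereocentre directs C10. The precursor comes from (R)-limonene oxide (C3–C9, including C7) and methyl propiolate.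

Key step: step 5

Numbering used throughout: ring A = C1, C2, C3, C4, C5, C10; ring B = C5 to C10; C14 = methyl on C10; C15 = methyl on C4; C11 (with C12, C13) = three-carbon unit on C7; α = face of H-5, β = face of C14. In the acyclic compounds 5–7 the chain locants map as chain C1 = C2, C2 = C1, C3 = C10, C4 = C9, C6 = C7, C8 = C5, C9 = C4, C10 = C3.

Remark: (4R)-limonene 1,2-oxide (cis/trans mixture), methyl propiolate and (3S)-3-methylpentanoic acid are taken as purchased.

Remark: the antipode of the ProPhenol ligand in step 2 is the one that delivers the 4S carbinol, to be confirmed by Mosher ester analysis of a trial run.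

**Step 1**
Reactants: 1 (4R)-limonene 1,2-oxide (cis/trans mixture)
Product: 3 (3R)-6-oxo-3-(prop-1-en-2-yl)heptanal, via p-menth-8-ene-1,2-diol 2 (not isolated)
Conditions: H5IO6, THF/H2O, 0 °C → rt
Reagents that add atoms: water, O
Why: Acid-promoted hydration of the epoxide and Malaprade glycol cleavage open the ring between the two oxygenated carbons, both epoxide diastereomers converging on one keto aldehyde, and the isopropenyl-bearing centre (future C7) is not touched.

**Step 2**
Reactants: 3 (3R)-6-oxo-3-(prop-1-en-2-yl)heptanal; 4 methyl propiolate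
Product: 5 methyl (4S,6R)-4-hydroxy-9-oxo-6-(prop-1-en-2-yl)dec-2-ynoate
Conditions: Me2Zn, ProPhenol ligand (antipode giving the 4S alcohol), Ph3PO, toluene, 0 °C; aq. NH4Cl
Reagents that add atoms: none
Why: Catalytic enantioselective alkynylation with the zinc alkynylide should add to the aldehyde in preference to the methyl ketone, the chiral dinuclear zinc catalyst setting the new carbinol centre (future C9) by reagent control.

**Step 3**
Reactants: 5 methyl (4S,6R)-4-hydroxy-9-oxo-6-(prop-1-en-2-yl)dec-2-ynoate
Product: 6 methyl (4S,6R)-4-(tert-butyldimethylsilyloxy)-9-oxo-6-(prop-1-en-2-yl)dec-2-ynoate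
Conditions: TBSCl, imidazole, DMF, 0 °C → rt
Reagents that add atoms: tert-butyldimethylsilyl chloride, CC(C)(C)[Si](C)(C)Cl
Why: Standard silylation of a secondary propargylic alcohol gives an ether that is stable to alkoxide base and prevents lactonisation to a butenolide after the next step.

**Step 4**
Reactants: 6 methyl (4S,6R)-4-(tert-butyldimethylsilyloxy)-9-oxo-6-(prop-1-en-2-yl)dec-2-ynoate
Product: 7 methyl (2Z,4S,6R)-4-(tert-butyldimethylsilyloxy)-3-methyl-9-oxo-6-(prop-1-en-2-yl)dec-2-enoate
Conditions: Me2CuLi (from MeLi and CuI), THF, −78 °C; MeOH then aq. NH4Cl at −78 °C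
Reagents that add atoms: lithium dimethylcuprate, [Li+].C[Cu-]C
Why: syn-Carbocupration of the ynoate and protonation of the vinylcopper with retention at low temperature should give the (Z)-enoate (ester cis to the silyloxy-bearing carbon) with the C14 methyl in place, the ketone being inert to the cuprate at −78 °C.

**Step 5**
Reactants: 7 methyl (2Z,4S,6R)-4-(tert-butyldimethylsilyloxy)-3-methyl-9-oxo-6-(prop-1-en-2-yl)dec-2-enoate
Product: 9 trans-decalin-2,4-dione (5α-H; 10β-methyl; 9β-OTBS; 7α-isopropenyl), via keto ester 8 (not isolated)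
Conditions: KOtBu (2.5 equiv), tBuOH, THF (0.02 M), 0 → 40 °C; then 1 M HCl
Reagents that add atoms: none
Why: KOtBu reversibly generates the C5 enolate of the methyl ketone, which adds to C10 of the (Z)-enoate (intramolecular Michael addition, 6-exo-trig, closing ring B and forming C5–C10); after proton transfer the C3 enolate attacks the ester carbon C2 and expels methoxide (intramolecular Claisen condensation, 6-exo-trig, closing ring A and forming C2–C3), and the β-diketonate so formed makes the cascade irreversible. The closest known reaction type is the Michael–Claisen [3+3] synthesis of cyclohexane-1,3-diones from ketones and α,β-unsaturated esters (dimedone-type annulation). C10 is controlled by the C9 stereocentre: allylic 1,3-strain in the (Z)-enoate keeps C9–H in the alkene plane syn to the ester, so the tether carbon C8 and the silyloxy group lie on opposite faces and the enolate, delivered from the C8 face, bonds anti to the C9 oxygen, which places the C10 methyl cis to that oxygen. C5 is set trans to the C10 methyl because the Michael adduct can epimerise α to the ketone and the Claisen closure should prefer the diequatorial, trans-decalin transition state. The step needs C5 and not C3 to attack C10, which ring size secures (six- against eight-membered), and it needs the alkene geometry and C9 to survive, which rests on the ketone being several pK units more acidic than the γ-hydrogens of the enoate and on the non-nucleophilic base.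

**Step 6**
Reactants: 9 trans-decalin-2,4-dione (5α-H; 10β-methyl; 9β-OTBS; 7α-isopropenyl)
Product: 10 4-oxo-2-en-2-yl triflate (C2(OTf)=C3–C4=O)
Conditions: Tf2O, pyridine, CH2Cl2, −78 → 0 °C
Reagents that add atoms: triflic anhydride, O=S(=O)(OS(=O)(=O)C(F)(F)F)C(F)(F)F
Why: O-sulfonylation of the enolised 1,3-dione should occur at the less hindered oxygen on C2, because C4 is flanked by the ring-fusion methine C5, so the C4 carbonyl is kept.

**Step 7**
Reactants: 10 4-oxo-2-en-2-yl triflate
Product: 11 enone (C2=C3–C4=O; 9β-OTBS; 7α-isopropenyl)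
Conditions: Pd(OAc)2 (cat.), PPh3, HCO2H, Bu3N, DMF, 60 °C
Reagents that add atoms: none
Why: Palladium-catalysed formate reduction of an enol triflate (oxidative addition to zerovalent palladium, decarboxylation of formate to a palladium hydride, reductive elimination) replaces the triflate by hydrogen and spares the isolated isopropenyl alkene and the silyl ether.

**Step 8**
Reactants: 11 enone (C2=C3–C4=O)
Product: 13 enol triflate (C3=C4–OTf), via lithium enolate 12 (not isolated)
Conditions: LiBH(sec-Bu)3, THF, −78 °C; then PhNTf2, −78 → 0 °C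
Reagents that add atoms: N-phenylbis(trifluoromethanesulfonimide), O=S(=O)(N(c1ccccc1)S(=O)(=O)C(F)(F)F)C(F)(F)F
Why: The bulky borohydride adds hydride 1,4 to the β-unsubstituted cyclohexenone, giving regiospecifically the C3=C4 enolate, which is trapped on oxygen by the triflimide.

**Step 9**
Reactants: 13 enol triflate (C3=C4–OTf)
Product: 14 3-ene with C15 methyl on C4 (9β-OTBS; 7α-isopropenyl)
Conditions: Me2CuLi (from MeLi and CuI), THF, −20 → 0 °C; aq. NH4Cl
Reagents that add atoms: lithium dimethylcuprate, [Li+].C[Cu-]C
Why: Cross-coupling of an enol triflate with a lithium dialkylcuprate replaces the triflate by methyl with retention of the alkene position, installing C15.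

**Step 10**
Reactants: 14 3-ene with C15 methyl on C4
Product: 15 3α,4α-epoxide
Conditions: mCPBA (1.05 equiv), NaHCO3, CH2Cl2, −10 °C
Reagents that add atoms: 3-chloroperbenzoic acid, O=C(OO)c1cccc(Cl)c1
Why: Prilezhaev epoxidation should be chemoselective for the trisubstituted ring alkene over the 1,1-disubstituted isopropenyl group (as in limonene) and should occur on the α face, anti to the axial C14 methyl, which fixes the C4 oxygen as α.

**Step 11**
Reactants: 15 3α,4α-epoxide
Product: 16 4α-hydroxy-4β-methyl compound (9β-OTBS; 7α-isopropenyl)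
Conditions: LiBHEt3, THF, 0 °C → reflux; aq. work-up
Reagents that add atoms: none
Why: Hydride opens the epoxide by SN2 attack at the less substituted C3 (the tertiary C4 is shielded by the syn-axial C14 methyl), so the oxygen stays on C4 on the α face and the equatorial tertiary alcohol with axial C15 results.

**Step 12**
Reactants: 16 4α-hydroxy-4β-methyl compound (9β-OTBS)
Product: 17 4α,9β-diol (7α-isopropenyl)
Conditions: Bu4NF, THF, rt → 50 °C
Reagents that add atoms: none
Why: Fluoride-induced desilylation frees the secondary C9 hydroxyl without affecting the tertiary alcohol or the alkene.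

**Step 13**
Reactants: 17 4α,9β-diol; 18 (3S)-3-methylpentanoic acid
Product: 19 9β-[(3S)-3-methylpentanoyloxy]-4α-ol (7α-isopropenyl)
Conditions: EDC·HCl, DMAP, CH2Cl2, rt
Reagents that add atoms: none
Why: Steglich esterification acylates only the secondary C9 hydroxyl, the tertiary C4 hydroxyl being unreactive, and the β-stereocentre of the acid cannot epimerise.

**Step 14**
Reactants: 19 9β-[(3S)-3-methylpentanoyloxy]-4α-ol (7α-isopropenyl)
Product: 20 allylic alcohol (C7–C(=CH2)–CH2OH)
Conditions: SeO2 (0.5 equiv), tBuOOH, CH2Cl2, rt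
Reagents that add atoms: tert-butyl hydroperoxide, CC(C)(C)OO (oxygen transferred through selenium dioxide, O=[Se]=O)
Why: Allylic oxidation with SeO2 (ene reaction then [2,3]-sigmatropic shift) attacks the methyl of the isopropenyl group in preference to the C7 methine, and any enal formed by over-oxidation converges in the next step.

**Step 15**
Reactants: 20 allylic alcohol (C7–C(=CH2)–CH2OH)
Product: 22 target acid CNP0471281.1, via enal 21 (not isolated)
Conditions: TEMPO (cat.), NaOCl (cat.), NaClO2, MeCN/phosphate buffer pH 6.7, 35 °C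
Reagents that add atoms: sodium chlorite, [Na+].[O-]Cl=O
Why: Oxoammonium oxidation of the primary allylic alcohol to the enal and chlorite (Pinnick-type) oxidation of the enal in the same buffered medium give the acrylic acid without touching the ester, the tertiary alcohol or the position of the alkene.

**Compound list**

1 | (4R)-limonene 1,2-oxide (cis/trans mixture) | CC12CC[C@H](CC1O2)C(C)=C | starting material
2 | (4R)-p-menth-8-ene-1,2-diol | CC1(O)CC[C@H](CC1O)C(C)=C | intermediate
3 | (3R)-6-oxo-3-(prop-1-en-2-yl)heptanal | O=CC[C@@H](CCC(C)=O)C(C)=C | intermediate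
4 | methyl propiolate | C#CC(=O)OC | starting material
5 | methyl (4S,6R)-4-hydroxy-9-oxo-6-(prop-1-en-2-yl)dec-2-ynoate | COC(=O)C#C[C@@H](O)C[C@@H](CCC(C)=O)C(C)=C | intermediate
6 | methyl (4S,6R)-4-(tert-butyldimethylsilyloxy)-9-oxo-6-(prop-1-en-2-yl)dec-2-ynoate | COC(=O)C#C[C@@H](O[Si](C)(C)C(C)(C)C)C[C@@H](CCC(C)=O)C(C)=C | intermediate
7 | methyl (2Z,4S,6R)-4-(tert-butyldimethylsilyloxy)-3-methyl-9-oxo-6-(prop-1-en-2-yl)dec-2-enoate | COC(=O)/C=C(C)\[C@@H](O[Si](C)(C)C(C)(C)C)C[C@@H](CCC(C)=O)C(C)=C | intermediate
8 | Michael adduct: ring-B keto ester, methyl [2-acetyl-6-(tert-butyldimethylsilyloxy)-1-methyl-4-isopropenylcyclohexyl]acetate, configuration as in 9 | C=C(C)[C@H]1C[C@H](O[Si](C)(C)C(C)(C)C)[C@@](C)(CC(=O)OC)[C@H](C(C)=O)C1 | intermediate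
9 | trans-decalin-2,4-dione: 5α-H, 10β-methyl, 9β-OTBS, 7α-isopropenyl | C=C(C)[C@H]1C[C@H](O[Si](C)(C)C(C)(C)C)[C@@]2(C)CC(=O)CC(=O)[C@@H]2C1 | intermediate
10 | vinylogous triflate of 9: C2(OTf)=C3–C4=O | C=C(C)[C@H]1C[C@H](O[Si](C)(C)C(C)(C)C)[C@@]2(C)CC(OS(=O)(=O)C(F)(F)F)=CC(=O)[C@@H]2C1 | intermediate
11 | enone: C2=C3–C4=O, 5α-H, 10β-methyl, 9β-OTBS, 7α-isopropenyl | C=C(C)[C@H]1C[C@H](O[Si](C)(C)C(C)(C)C)[C@@]2(C)CC=CC(=O)[C@@H]2C1 | intermediate
12 | lithium enolate: C3=C4–OLi | [Li+].C=C(C)[C@H]1C[C@H](O[Si](C)(C)C(C)(C)C)[C@@]2(C)CCC=C([O-])[C@@H]2C1 | intermediate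
13 | enol triflate: C3=C4–OTf | C=C(C)[C@H]1C[C@H](O[Si](C)(C)C(C)(C)C)[C@@]2(C)CCC=C(OS(=O)(=O)C(F)(F)F)[C@@H]2C1 | intermediate
14 | 9β-OTBS-7-epi-eudesma-3,11-diene (C15 methyl on C4, C3=C4) | C=C(C)[C@H]1C[C@H](O[Si](C)(C)C(C)(C)C)[C@@]2(C)CCC=C(C)[C@@H]2C1 | intermediate
15 | 3α,4α-epoxide of 14 | C=C(C)[C@H]1C[C@H](O[Si](C)(C)C(C)(C)C)[C@@]2(C)CC[C@H]3O[C@@]3(C)[C@@H]2C1 | intermediate
16 | 4α-hydroxy-4β-methyl-9β-OTBS-7α-isopropenyl trans-decalin | C=C(C)[C@H]1C[C@H](O[Si](C)(C)C(C)(C)C)[C@@]2(C)CCC[C@@](C)(O)[C@@H]2C1 | intermediate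
17 | 4α,9β-diol (7-epi-eudesm-11-ene-4α,9β-diol) | C=C(C)[C@H]1C[C@H](O)[C@@]2(C)CCC[C@@](C)(O)[C@@H]2C1 | intermediate
18 | (3S)-3-methylpentanoic acid | O=C(O)C[C@@H](C)CC | starting material
19 | 9β-[(3S)-3-methylpentanoyloxy]-7-epi-eudesm-11-en-4α-ol | C=C(C)[C@H]1C[C@H](OC(=O)C[C@@H](C)CC)[C@@]2(C)CCC[C@@](C)(O)[C@@H]2C1 | intermediate
20 | allylic alcohol: 12-hydroxy derivative of 19 (C7–C(=CH2)CH2OH) | C=C(CO)[C@H]1C[C@H](OC(=O)C[C@@H](C)CC)[C@@]2(C)CCC[C@@](C)(O)[C@@H]2C1 | intermediate
21 | enal: 12-oxo derivative of 19 (C7–C(=CH2)CHO) | C=C(C=O)[C@H]1C[C@H](OC(=O)C[C@@H](C)CC)[C@@]2(C)CCC[C@@](C)(O)[C@@H]2C1 | intermediate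
22 | 2-[(2R,4S,4aS,8R,8aR)-8-hydroxy-4a,8-dimethyl-4-{[(3S)-3-methylpentanoyl]oxy}decahydronaphthalen-2-yl]prop-2-enoic acid | C=C(C(=O)O)[C@H]1C[C@H](OC(=O)C[C@@H](C)CC)[C@@]2(C)CCC[C@@](C)(O)[C@@H]2C1 | target

**Totals.** Total step count: 15. Longest linear sequence: 15 steps (1 → 22); 4 and 18 are purchased.

**Steps most likely to fail**

Step 5 (key step). Two processes may interfere. Deprotonation at a γ-position of the enoate (C9–H or the C14 methyl) would give a dienolate, scrambling the alkene geometry and the C9 configuration and so eroding control of C10. Ring A may also close through a cis-fused transition state that avoids the axial isopropenyl group. The fallback sets out from 7 and separates the two bond formations under conditions without free base in the first one. Soft enolisation (TMSCl, NaI, Et3N, MeCN) should give the more substituted silyl enol ether F3. A Mukaiyama–Michael cyclisation (TiCl4, CH2Cl2, −78 °C) should then form C5–C10 and give keto ester 8, which is isolated. Claisen closure with LiN(SiMe3)2 (THF, −78 → 0 °C) comes back to the route at 9; by then C9 is no longer allylic and cannot be deprotonated. A cis-fused by-product could be corrected later, since C5 of enone 11 is epimerisable α to the ketone.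

Step 2. The keto aldehyde may undergo intramolecular aldol reaction under the zinc alkoxide conditions, and facial control at the new carbinol may be incomplete. The fallback sets out from 3. Addition of the lithium acetylide of 4 (LiN(SiMe3)2, THF, −78 °C) should give the C4-epimeric propargylic alcohols F1 without stereocontrol. Dess–Martin oxidation should give ynone F2. Asymmetric transfer hydrogenation with RuCl[(S,S)-TsDPEN](p-cymene) in iPrOH should reduce the ynone in preference to the dialkyl ketone and, by analogy with aryl and alkynyl ketones, give the 4S alcohol, coming back to the route at 5.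

Step 6. Sulfonylation may be poorly regioselective between the two oxygens of the enolised dione, giving the triflate on the C4 oxygen and, after reduction, the transposed enone. The fallback avoids the dione altogether and sets out from 7. The cascade is stopped at the Michael stage (KOtBu 0.2 equiv, tBuOH/THF, −20 °C) and keto ester 8 is isolated. iBu2AlH should reduce ester and ketone to diol F4, and Dess–Martin periodinane should give keto aldehyde F5. Intramolecular aldol condensation (KOH, MeOH), in which only the C3 enolate and the C2 aldehyde can form an unstrained ring, closes ring A and comes back to the route at 11.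

**Further compounds**

F1 | step 2 | methyl (6R)-4-hydroxy-9-oxo-6-(prop-1-en-2-yl)dec-2-ynoate, mixture of C4 epimers | COC(=O)C#CC(O)C[C@@H](CCC(C)=O)C(C)=C
F2 | step 2 | methyl (6R)-4,9-dioxo-6-(prop-1-en-2-yl)dec-2-ynoate | COC(=O)C#CC(=O)C[C@@H](CCC(C)=O)C(C)=C
F3 | step 5 | methyl (2Z,4S,6R)-4-(tert-butyldimethylsilyloxy)-3-methyl-6-(prop-1-en-2-yl)-9-(trimethylsilyloxy)deca-2,8-dienoate | COC(=O)/C=C(C)\[C@@H](O[Si](C)(C)C(C)(C)C)C[C@@H](CC=C(C)O[Si](C)(C)C)C(C)=C
F4 | step 6 | ring-B diol: C10 CH2CH2OH and C5 CH(OH)CH3, otherwise as 8 (carbinol epimers) | C=C(C)[C@H]1C[C@H](O[Si](C)(C)C(C)(C)C)[C@@](C)(CCO)[C@H](C(C)O)C1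
F5 | step 6 | ring-B keto aldehyde: C10 CH2CHO and C5 acetyl, otherwise as 8 | C=C(C)[C@H]1C[C@H](O[Si](C)(C)C(C)(C)C)[C@@](C)(CC=O)[C@H](C(C)=O)C1
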